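**Plan**
- Retrosynthesis cuts the two ester C–O bonds (α-linolenic acid), then C11'=C12' and C11=C12 (Wittig), leaving a β-end C15 phosphonium salt, the C10 trienedial and an ε-end C15 hydroxy aldehyde.
- In the β-ring, C2–C3 and C1–C6 are cut together: the ring holds an isobutene unit (C1(CH3)2–C2H2) lodged between the oxygen-bearing C3 and the olefinic C6 that carries the chain. It therefore arises from isobutene and an acyclic C3–C10 dienone whose C3 is an acetal carbon and whose C5=C6 bond is the terminating nucleophile (a formal [4+2] cation–olefin annulation).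
- Forward order: acyclic dienone acetal → annulation (β-ring with side chain C7–C10 in place) → C15 salt → C25 aldehyde → C25 salt; ε-end from (R)-α-ionone; Wittig union; double esterification last.
- Stereochemistry: C3 from a (2R,4R)-pentane-2,4-diol acetal template in the annulation; C6' from (R)-α-ionone; C3' by hydride delivery cis to the chain; E-olefins from the olefinations plus thermal equilibration; Z-olefins from α-linolenic acid.

Key step: step 4

Remark: positions are cited in carotenoid numbering (C1–C6 β-ring, C1'–C6' ε-ring); (R)-α-ionone, (2R,4R)-pentane-2,4-diol, 2,7-dimethylocta-2,4,6-trienedial and α-linolenic acid are taken as purchasable, and the sense of induction of the dioxane template is taken from the accepted model for its TiCl4-mediated openings (attack anti to the C–O bond next to the axial methyl group).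

**Route**

Step 1
Reactants: 1 4,4-dimethoxybutan-2-one
Product: 2 5,5-dimethoxy-3-methylpent-1-yn-3-ol (racemic)
Conditions: HC≡CMgBr (1.3 equiv), THF, 0 °C; aq. NH4Cl
Reagents that add atoms: ethynylmagnesium bromide, C#C[Mg]Br
Why: Grignard 1,2-addition of an acetylide to the methyl ketone; the carbinol centre disappears in step 3 and need not be controlled.

Step 2
Reactants: 2 5,5-dimethoxy-3-methylpent-1-yn-3-ol; 3 (2R,4R)-pentane-2,4-diol
Product: 4 1-[(4R,6R)-4,6-dimethyl-1,3-dioxan-2-yl]-2-methylbut-3-yn-2-ol (both carbinol epimers)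
Conditions: PPTS (5 mol %), toluene, 50 °C, MeOH removed under reduced pressure
Reagents that add atoms: none
Why: acid-catalysed transacetalisation driven by removal of methanol; the two stereocentres of the diol are carried in unchanged and turn the acetal into the chiral template for step 4.

Step 3
Reactants: 4 1-[(4R,6R)-4,6-dimethyl-1,3-dioxan-2-yl]-2-methylbut-3-yn-2-ol
Product: 6 (3E,5E)-7-[(4R,6R)-4,6-dimethyl-1,3-dioxan-2-yl]-6-methylhepta-3,5-dien-2-one, via allenyl ketone 5 (not isolated)
Conditions: 2-methoxypropene (4 equiv), PPTS (1 mol %), toluene, sealed vessel, 100 °C; concentrate; NaOH (0.1 equiv), MeOH, 0 °C; chromatography (removal of the 5Z isomer)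
Reagents that add atoms: 2-methoxypropene, COC(C)=C
Why: Saucy–Marbet rearrangement (propargyl vinyl ether Claisen, a [3,3] shift) should give the β-allenyl ketone, which mild base moves into conjugation as in the pseudoionone synthesis; excess enol ether scavenges methanol and so protects the dioxane.

Step 4
Reactants: 6 (3E,5E)-7-[(4R,6R)-4,6-dimethyl-1,3-dioxan-2-yl]-6-methylhepta-3,5-dien-2-one; 7 isobutene (2-methylpropene)
Product: 9 (3E)-4-[(4R)-4-{[(2R,4R)-4-hydroxypentan-2-yl]oxy}-2,6,6-trimethylcyclohex-1-en-1-yl]but-3-en-2-one, via tertiary carbocation 8 (not isolated)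
Conditions: TiCl4 (2.2 equiv), CH2Cl2, –78 °C; isobutene (1.5 equiv) added slowly as a cold CH2Cl2 solution; –78 → –40 °C; aq. NaHCO3
Reagents that add atoms: none
Why: Proposed new method: TiCl4 binds the dioxane oxygen that flanks the axial methyl group and loosens that C3–O bond, isobutene attacks the incipient oxocarbenium carbon C3 through its CH2 terminus anti to the leaving oxygen (Prins addition, forming C2–C3) and so gives tertiary cation 8 at C1, which is trapped by C6 of the C5=C6 bond (forming C1–C6), and the tertiary C5 cation then loses the C6 proton to give the conjugated dienone. The closest known reaction types are the TiCl4-mediated opening of 2,4-pentanediol acetals by allylsilanes and by tethered alkenes (acetal-initiated cation–olefin cyclisation) and the acid-mediated pseudoionone-to-ionone ring closure; new is the intermolecular insertion of an unactivated 1,1-disubstituted alkene between the two events as a formal [4+2] annulation. The six-membered ring closes in the 6-endo-trig mode through a chair with the C3 alkoxy group and the C6 side chain equatorial. The only new stereocentre, C3, should be set (R) by the (4R,6R)-dioxane template, because the nucleophile enters with inversion at the C–O bond next to the axial methyl group. The step needs single capture of the oxocarbenium ion by isobutene without oligomerisation (low stationary isobutene concentration, low temperature, faster intramolecular trapping of 8), 6-endo instead of 5-exo closure (tertiary C5 cation, carbonyl-polarised diene) and proton loss towards C6 (axial, doubly allylic C6–H, conjugation with the enone); a C4=C5 isomer or a C5 chloride would be converged in step 6.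

Step 5
Reactants: 9 (3E)-4-[(4R)-4-{[(2R,4R)-4-hydroxypentan-2-yl]oxy}-2,6,6-trimethylcyclohex-1-en-1-yl]but-3-en-2-one
Product: 10 (3E)-4-[(4R)-2,6,6-trimethyl-4-{[(2R)-4-oxopentan-2-yl]oxy}cyclohex-1-en-1-yl]but-3-en-2-one
Conditions: Dess–Martin periodinane (1.3 equiv), NaHCO3, CH2Cl2, 0 °C → rt
Reagents that add atoms: none
Why: Dess–Martin oxidation of the secondary alcohol of the spent template makes the ether a β-alkoxy ketone that can leave by elimination; the dienone and the C3 centre are not touched.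

Step 6
Reactants: 10 (3E)-4-[(4R)-2,6,6-trimethyl-4-{[(2R)-4-oxopentan-2-yl]oxy}cyclohex-1-en-1-yl]but-3-en-2-one
Product: 11 (3E)-4-[(4R)-4-hydroxy-2,6,6-trimethylcyclohex-1-en-1-yl]but-3-en-2-one [(3R)-3-hydroxy-β-ionone]
Conditions: KOH (0.5 equiv), MeOH–THF, 0 °C, then 40 °C
Reagents that add atoms: none
Why: E1cB (retro-oxa-Michael) elimination releases the C3 oxygen without breaking the C3–O bond, so the configuration is kept; once the hydroxyl is free the same base should move any β,γ-isomer into the conjugated C5=C6 position through the extended enolate.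

Step 7
Reactants: 11 (3E)-4-[(4R)-4-hydroxy-2,6,6-trimethylcyclohex-1-en-1-yl]but-3-en-2-one
Product: 12 (1R)-4-[(1E)-3-hydroxy-3-methylpenta-1,4-dien-1-yl]-3,5,5-trimethylcyclohex-3-en-1-ol (both carbinol epimers)
Conditions: CH2=CHMgBr (3.5 equiv), THF, –30 → 0 °C; aq. NH4Cl
Reagents that add atoms: vinylmagnesium bromide, C=C[Mg]Br
Why: Grignard 1,2-addition to the dienone carbonyl (the vinyl-β-ionol reaction type); the new carbinol centre is removed in step 8, so both epimers serve.

Step 8
Reactants: 12 (1R)-4-[(1E)-3-hydroxy-3-methylpenta-1,4-dien-1-yl]-3,5,5-trimethylcyclohex-3-en-1-ol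
Product: 13 [(2E,4E)-5-[(4R)-4-hydroxy-2,6,6-trimethylcyclohex-1-en-1-yl]-3-methylpenta-2,4-dien-1-yl]triphenylphosphonium bromide
Conditions: PPh3·HBr (1.05 equiv), MeOH, 0 °C → rt; crystallisation
Reagents that add atoms: triphenylphosphine hydrobromide, [PH+](c1ccccc1)(c1ccccc1)c1ccccc1.[Br-]
Why: SN1-type allylic transposition: the tertiary bis-allylic alcohol ionises and PPh3 captures the pentadienyl cation at its primary terminus to give the conjugated 2E,4E salt, while the homoallylic ring hydroxyl is not ionised.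

Step 9
Reactants: 13 [(2E,4E)-5-[(4R)-4-hydroxy-2,6,6-trimethylcyclohex-1-en-1-yl]-3-methylpenta-2,4-dien-1-yl]triphenylphosphonium bromide; 14 (2E,4E,6E)-2,7-dimethylocta-2,4,6-trienedial
Product: 16 (3R)-3-hydroxy-12'-apo-β-caroten-12'-al, via phosphorus ylide 15 (not isolated)
Conditions: NaOMe (1.1 equiv), 14 (2 equiv), MeOH–CH2Cl2, –10 °C → rt; then heptane, reflux (11Z → 11E); chromatography
Reagents that add atoms: none
Why: Wittig olefination of the symmetrical dialdehyde used in excess should give the mono-adduct with the new C11=C12 bond; the unhindered Z isomer equilibrates thermally to E.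

Step 10
Reactants: 16 (3R)-3-hydroxy-12'-apo-β-caroten-12'-al
Product: 17 (3R)-12'-apo-β-carotene-3,12'-diol
Conditions: NaBH4 (0.5 equiv), EtOH–THF, 0 °C
Reagents that add atoms: none
Why: borohydride 1,2-reduction of the conjugated aldehyde to the primary polyenyl alcohol; nothing else in 16 is reducible under these conditions.

Step 11
Reactants: 17 (3R)-12'-apo-β-carotene-3,12'-diol
Product: 18 [(3R)-3-hydroxy-12'-apo-β-caroten-12'-yl]triphenylphosphonium bromide
Conditions: PPh3·HBr (1.05 equiv), MeOH–CH2Cl2, 0 °C → rt, dark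
Reagents that add atoms: triphenylphosphine hydrobromide, [PH+](c1ccccc1)(c1ccccc1)c1ccccc1.[Br-]
Why: SN1 substitution of the polyenylic alcohol by PPh3 (the retinol-to-retinylphosphonium reaction type); the terminal salt keeps full conjugation and the ring hydroxyl is inert.

Step 12
Reactants: 19 (R)-α-ionone [(3E)-4-[(1R)-2,6,6-trimethylcyclohex-2-en-1-yl]but-3-en-2-one]
Product: 20 (2E,4E)-3-methyl-5-[(1R)-2,6,6-trimethylcyclohex-2-en-1-yl]penta-2,4-dienenitrile
Conditions: (EtO)2P(O)CH2CN (1.3 equiv), NaH (1.3 equiv), THF, 0 °C → rt; chromatography (removal of the 2Z isomer)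
Reagents that add atoms: diethyl cyanomethylphosphonate, N#CCP(=O)(OCC)OCC
Why: Horner–Wadsworth–Emmons olefination of the methyl ketone should give mainly the 2E dienenitrile; C6' comes from 19 and is not deprotonated by the stabilised phosphonate anion.

Step 13
Reactants: 20 (2E,4E)-3-methyl-5-[(1R)-2,6,6-trimethylcyclohex-2-en-1-yl]penta-2,4-dienenitrile
Product: 21 (2E,4E)-3-methyl-5-[(1R)-2,6,6-trimethyl-4-oxocyclohex-2-en-1-yl]penta-2,4-dienenitrile
Conditions: Rh2(C6H10NO)4 (dirhodium tetracaprolactamate, 1 mol %), t-BuOOH (70% aq., 5 equiv), 1,2-dichloroethane, 40 °C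
Reagents that add atoms: tert-butyl hydroperoxide, CC(C)(C)OO
Why: radical allylic oxidation (hydrogen abstraction by tert-butylperoxyl, then collapse of the allylic peroxide to the enone) should occur at the ring CH2 (C3'), the only unhindered allylic methylene, the C6'–H being shielded by the gem-dimethyl group; base-free conditions protect the now vinylogously acidic C6' centre.

Step 14
Reactants: 21 (2E,4E)-3-methyl-5-[(1R)-2,6,6-trimethyl-4-oxocyclohex-2-en-1-yl]penta-2,4-dienenitrile
Product: 22 (2E,4E)-5-[(1R,4R)-4-hydroxy-2,6,6-trimethylcyclohex-2-en-1-yl]-3-methylpenta-2,4-dienenitrile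
Conditions: LiBH(s-Bu)3 (1.2 equiv), THF, –78 °C; MeOH, aq. NH4Cl
Reagents that add atoms: none
Why: 1,2-reduction of the β,β-disubstituted cyclohexenone by a bulky borohydride: in the half-chair with the dienyl chain pseudoaxial, the axial methyl of the gem-dimethyl group blocks the face syn to it, so hydride should enter from the chain-bearing face and the hydroxyl should come out trans to the chain (3'R).

Step 15
Reactants: 22 (2E,4E)-5-[(1R,4R)-4-hydroxy-2,6,6-trimethylcyclohex-2-en-1-yl]-3-methylpenta-2,4-dienenitrile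
Product: 23 (2E,4E)-5-[(1R,4R)-4-hydroxy-2,6,6-trimethylcyclohex-2-en-1-yl]-3-methylpenta-2,4-dienal
Conditions: i-Bu2AlH (2.5 equiv), CH2Cl2, –78 → –40 °C; aq. KNaC4H4O6 (potassium sodium tartrate), 0 °C
Reagents that add atoms: water, O
Why: partial reduction of the nitrile by i-Bu2AlH to the N-aluminio imine and hydrolysis on work-up give the aldehyde (its oxygen comes from water); the free hydroxyl only consumes one hydride and the neutral work-up spares the allylic C3'–O bond.

Step 16
Reactants: 18 [(3R)-3-hydroxy-12'-apo-β-caroten-12'-yl]triphenylphosphonium bromide; 23 (2E,4E)-5-[(1R,4R)-4-hydroxy-2,6,6-trimethylcyclohex-2-en-1-yl]-3-methylpenta-2,4-dienal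
Product: 25 (3R,3'R,6'R)-β,ε-carotene-3,3'-diol (lutein), via phosphorus ylide 24 (not isolated)
Conditions: NaOMe (1.2 equiv), MeOH–CH2Cl2, 0 °C → rt, argon, dark; then heptane–EtOH, reflux (Z → E); crystallisation
Reagents that add atoms: none
Why: Wittig olefination forming C11'=C12' (the retinyl ylide plus retinal reaction type); thermal equilibration and crystallisation should give the all-E polyene, and the ε-ring (C4'=C5', C6'–H) tolerates methoxide at room temperature.

Step 17
Reactants: 25 (3R,3'R,6'R)-β,ε-carotene-3,3'-diol; 26 α-linolenic acid [(9Z,12Z,15Z)-octadeca-9,12,15-trienoic acid]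
Product: 27 (3R,3'R,6'R)-β,ε-carotene-3,3'-diyl bis[(9Z,12Z,15Z)-octadeca-9,12,15-trienoate] (CNP0400996.1)
Conditions: 26 (2.6 equiv), EDC·HCl (3 equiv), DMAP (0.5 equiv), CH2Cl2, 0 °C → rt, argon, dark
Reagents that add atoms: none
Why: Steglich esterification acylates both secondary hydroxyls at oxygen, so C3 and C3' keep their configuration, and the mild non-acidic conditions spare the allylic C3'–O bond, the polyene and the skipped Z-triene of the acyl chains.

**Compound list**

1 | 4,4-dimethoxybutan-2-one | CC(=O)CC(OC)OC | starting material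
2 | 5,5-dimethoxy-3-methylpent-1-yn-3-ol (racemic) | COC(CC(C)(O)C#C)OC | intermediate
3 | (2R,4R)-pentane-2,4-diol | C[C@@H](O)C[C@@H](C)O | starting material
4 | 1-[(4R,6R)-4,6-dimethyl-1,3-dioxan-2-yl]-2-methylbut-3-yn-2-ol (both carbinol epimers) | C[C@@H]1C[C@@H](C)OC(CC(C)(O)C#C)O1 | intermediate
5 | 7-[(4R,6R)-4,6-dimethyl-1,3-dioxan-2-yl]-6-methylhepta-4,5-dien-2-one (allenyl ketone, both allene epimers) | C[C@@H]1C[C@@H](C)OC(CC(C)=C=CCC(C)=O)O1 | intermediate (not isolated)
6 | (3E,5E)-7-[(4R,6R)-4,6-dimethyl-1,3-dioxan-2-yl]-6-methylhepta-3,5-dien-2-one | C[C@@H]1C[C@@H](C)OC(C/C(C)=C/C=C/C(C)=O)O1 | intermediate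
7 | isobutene (2-methylpropene) | CC(C)=C | starting material
8 | tertiary carbocation: (6E,8E)-2,6-dimethyl-10-oxo-4-{[(2R,4R)-4-(trichlorotitaniooxy)pentan-2-yl]oxy}undeca-6,8-dien-2-ylium, C4 configured as C3 of 9 | C[C@@H](O[Ti](Cl)(Cl)Cl)C[C@@H](C)O[C@@H](C[C+](C)C)C/C(C)=C/C=C/C(C)=O | intermediate (not isolated)
9 | (3E)-4-[(4R)-4-{[(2R,4R)-4-hydroxypentan-2-yl]oxy}-2,6,6-trimethylcyclohex-1-en-1-yl]but-3-en-2-one | C[C@@H](O)C[C@@H](C)O[C@@H]1CC(C)=C(/C=C/C(C)=O)C(C)(C)C1 | intermediate
10 | (3E)-4-[(4R)-2,6,6-trimethyl-4-{[(2R)-4-oxopentan-2-yl]oxy}cyclohex-1-en-1-yl]but-3-en-2-one | CC(=O)C[C@@H](C)O[C@@H]1CC(C)=C(/C=C/C(C)=O)C(C)(C)C1 | intermediate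
11 | (3E)-4-[(4R)-4-hydroxy-2,6,6-trimethylcyclohex-1-en-1-yl]but-3-en-2-one | O[C@@H]1CC(C)=C(/C=C/C(C)=O)C(C)(C)C1 | intermediate
12 | (1R)-4-[(1E)-3-hydroxy-3-methylpenta-1,4-dien-1-yl]-3,5,5-trimethylcyclohex-3-en-1-ol (both carbinol epimers) | O[C@@H]1CC(C)=C(/C=C/C(C)(O)C=C)C(C)(C)C1 | intermediate
13 | [(2E,4E)-5-[(4R)-4-hydroxy-2,6,6-trimethylcyclohex-1-en-1-yl]-3-methylpenta-2,4-dien-1-yl]triphenylphosphonium bromide | O[C@@H]1CC(C)=C(/C=C/C(C)=C/C[P+](c2ccccc2)(c2ccccc2)c2ccccc2)C(C)(C)C1.[Br-] | intermediate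
14 | (2E,4E,6E)-2,7-dimethylocta-2,4,6-trienedial | O=C/C(C)=C/C=C/C=C(C)/C=O | starting material
15 | [(2E,4E)-5-[(4R)-4-hydroxy-2,6,6-trimethylcyclohex-1-en-1-yl]-3-methylpenta-2,4-dien-1-ylidene]triphenyl-λ5-phosphane | O[C@@H]1CC(C)=C(/C=C/C(C)=C/C=P(c2ccccc2)(c2ccccc2)c2ccccc2)C(C)(C)C1 | intermediate (not isolated)
16 | (3R)-3-hydroxy-12'-apo-β-caroten-12'-al | O[C@@H]1CC(C)=C(/C=C/C(C)=C/C=C/C(C)=C/C=C/C=C(C)/C=O)C(C)(C)C1 | intermediate
17 | (3R)-12'-apo-β-carotene-3,12'-diol | O[C@@H]1CC(C)=C(/C=C/C(C)=C/C=C/C(C)=C/C=C/C=C(C)/CO)C(C)(C)C1 | intermediate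
18 | [(3R)-3-hydroxy-12'-apo-β-caroten-12'-yl]triphenylphosphonium bromide | O[C@@H]1CC(C)=C(/C=C/C(C)=C/C=C/C(C)=C/C=C/C=C(C)/C[P+](c2ccccc2)(c2ccccc2)c2ccccc2)C(C)(C)C1.[Br-] | intermediate
19 | (R)-α-ionone, (3E)-4-[(1R)-2,6,6-trimethylcyclohex-2-en-1-yl]but-3-en-2-one | CC(=O)/C=C/[C@H]1C(C)=CCCC1(C)C | starting material
20 | (2E,4E)-3-methyl-5-[(1R)-2,6,6-trimethylcyclohex-2-en-1-yl]penta-2,4-dienenitrile | N#C/C=C(C)/C=C/[C@H]1C(C)=CCCC1(C)C | intermediate
21 | (2E,4E)-3-methyl-5-[(1R)-2,6,6-trimethyl-4-oxocyclohex-2-en-1-yl]penta-2,4-dienenitrile | N#C/C=C(C)/C=C/[C@H]1C(C)=CC(=O)CC1(C)C | intermediate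
22 | (2E,4E)-5-[(1R,4R)-4-hydroxy-2,6,6-trimethylcyclohex-2-en-1-yl]-3-methylpenta-2,4-dienenitrile | N#C/C=C(C)/C=C/[C@H]1C(C)=C[C@H](O)CC1(C)C | intermediate
23 | (2E,4E)-5-[(1R,4R)-4-hydroxy-2,6,6-trimethylcyclohex-2-en-1-yl]-3-methylpenta-2,4-dienal | O=C/C=C(C)/C=C/[C@H]1C(C)=C[C@H](O)CC1(C)C | intermediate
24 | [(3R)-3-hydroxy-12'-apo-β-caroten-12'-ylidene]triphenyl-λ5-phosphane | O[C@@H]1CC(C)=C(/C=C/C(C)=C/C=C/C(C)=C/C=C/C=C(C)/C=P(c2ccccc2)(c2ccccc2)c2ccccc2)C(C)(C)C1 | intermediate (not isolated)
25 | (3R,3'R,6'R)-β,ε-carotene-3,3'-diol (lutein) | O[C@@H]1CC(C)=C(/C=C/C(C)=C/C=C/C(C)=C/C=C/C=C(C)/C=C/C=C(C)/C=C/[C@H]2C(C)=C[C@H](O)CC2(C)C)C(C)(C)C1 | intermediate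
26 | α-linolenic acid, (9Z,12Z,15Z)-octadeca-9,12,15-trienoic acid | CC/C=C\C/C=C\C/C=C\CCCCCCCC(=O)O | starting material
27 | (3R,3'R,6'R)-β,ε-carotene-3,3'-diyl bis[(9Z,12Z,15Z)-octadeca-9,12,15-trienoate] | CC/C=C\C/C=C\C/C=C\CCCCCCCC(=O)O[C@@H]1CC(C)=C(/C=C/C(C)=C/C=C/C(C)=C/C=C/C=C(C)/C=C/C=C(C)/C=C/[C@H]2C(C)=C[C@H](OC(=O)CCCCCCC/C=C\C/C=C\C/C=C\CC)CC2(C)C)C(C)(C)C1 | target

**Count and risks**

Total step count: 17. Longest linear sequence: 13 steps (steps 1–11, 16 and 17).

Steps most likely to fail: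

1. Step 4 (Proposed new method). Cation 8 may add further isobutene or be quenched by chloride or proton loss before the ring closes; facial control by the template may erode with a simple alkene as nucleophile; the acetal may lose a C4 proton to an enol ether; and the final proton may be lost to the non-conjugated side. The fallback separates the two bond formations and uses known chemistry. It sets out from 6: Hosomi–Sakurai-type opening of the acetal with trimethyl(2-methylallyl)silane and TiCl4 in CH2Cl2 at –78 °C (the established allylsilane opening of pentanediol acetals) should give (3E,5E,8S)-8-{[(2R,4R)-4-hydroxypentan-2-yl]oxy}-6,10-dimethylundeca-3,5,10-trien-2-one F1 with the same sense of induction. A separate Brønsted acid ring closure of F1 (85% H3PO4 or MeSO3H in MeNO2, 0 °C; the pseudoionone-to-ionone reaction type, protonation of the 1,1-disubstituted alkene giving the same tertiary cation) should then lead back to the route at 9, any C4=C5 isomer being converged in step 6.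

2. Step 14. Hydride delivery may show poor facial selectivity because the controlling chain is remote from the carbonyl, and conjugate reduction may compete. The fallback accepts the opposite selectivity and inverts. It sets out from 21: Luche reduction (NaBH4, CeCl3·7H2O, MeOH, –20 °C; axial attack of the small hydride) should give mainly the cis alcohol (2E,4E)-5-[(1R,4S)-4-hydroxy-2,6,6-trimethylcyclohex-2-en-1-yl]-3-methylpenta-2,4-dienenitrile F2. Mitsunobu inversion (4-nitrobenzoic acid, PPh3, DIAD, THF, 0 °C) should give (1R,4R)-4-[(1E,3E)-4-cyano-3-methylbuta-1,3-dien-1-yl]-3,5,5-trimethylcyclohex-2-en-1-yl 4-nitrobenzoate F3. Methanolysis (K2CO3, MeOH) returns to the route at 22.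

3. Step 3. The dioxane may exchange or open under acid at the Claisen temperature, and the allene-to-dienone isomerisation may be incomplete or give an unfavourable mixture at the trisubstituted double bond. The fallback builds the dienone by olefinations and installs the template last. It sets out from 1: Horner–Wadsworth–Emmons reaction with triethyl phosphonoacetate and NaH should give ethyl (2E)-5,5-dimethoxy-3-methylpent-2-enoate F4 (E isomer separated). i-Bu2AlH reduction gives (2E)-5,5-dimethoxy-3-methylpent-2-en-1-ol F5, and MnO2 oxidation gives (2E)-5,5-dimethoxy-3-methylpent-2-enal F6. Wittig reaction with 1-(triphenyl-λ5-phosphanylidene)propan-2-one gives (3E,5E)-8,8-dimethoxy-6-methylocta-3,5-dien-2-one F7. Acetal exchange with 3 (PPTS, toluene, removal of methanol) returns to the route at 6.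

Further compounds
F1 | step 4 | (3E,5E,8S)-8-{[(2R,4R)-4-hydroxypentan-2-yl]oxy}-6,10-dimethylundeca-3,5,10-trien-2-one | C[C@@H](O)C[C@@H](C)O[C@@H](CC(C)=C)C/C(C)=C/C=C/C(C)=O
F2 | step 14 | (2E,4E)-5-[(1R,4S)-4-hydroxy-2,6,6-trimethylcyclohex-2-en-1-yl]-3-methylpenta-2,4-dienenitrile | N#C/C=C(C)/C=C/[C@H]1C(C)=C[C@@H](O)CC1(C)C
F3 | step 14 | (1R,4R)-4-[(1E,3E)-4-cyano-3-methylbuta-1,3-dien-1-yl]-3,5,5-trimethylcyclohex-2-en-1-yl 4-nitrobenzoate | N#C/C=C(C)/C=C/[C@H]1C(C)=C[C@H](OC(=O)c2ccc(cc2)[N+](=O)[O-])CC1(C)C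
F4 | step 3 | ethyl (2E)-5,5-dimethoxy-3-methylpent-2-enoate | CCOC(=O)/C=C(C)/CC(OC)OC
F5 | step 3 | (2E)-5,5-dimethoxy-3-methylpent-2-en-1-ol | OC/C=C(C)/CC(OC)OC
F6 | step 3 | (2E)-5,5-dimethoxy-3-methylpent-2-enal | O=C/C=C(C)/CC(OC)OC
F7 | step 3 | (3E,5E)-8,8-dimethoxy-6-methylocta-3,5-dien-2-one | CC(=O)/C=C/C=C(C)/CC(OC)OC
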